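**Retrosynthetic overview**
1. The 12-membered ring is opened at both C4–C15 bonds: one monomer carrying a C4 dienyl triflate and a C15 alkylzinc is joined head to tail twice by Negishi coupling, then desilylated.
2. The strategy rests on the bicyclo[3.1.0]hex-2-ene of each half: ring A (C1, C3, C4, C5, C10) with its tetrasubstituted C4=C5 bond, fused to the cyclopropane C1–C2–C3. This is the product pattern of a 3-acetoxy-1,5-enyne with the alkyne on C5 and the vinyl group on C10 of ring B, and the C4 oxygen it leaves becomes the coupling handle.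
3. The enyne comes from a ring B ketone by ethynylation at C5. The C10 quaternary centre and the C9 carbinol come from vinyl addition and semipinacol 1,2-vinyl shift on an epoxy quinone monoketal.
4. The quinone monoketal comes from a phenol by oxidative dearomatisation. C11 is set on the arene by desymmetrising reduction of an aryl(methyl)malonate.
5. Ring order: ring B (arene to dienone), then ring A and the cyclopropane together (step 13), then the macrocycle (step 16).

Key step: step 13

Numbering: lindenane numbering of each half is used throughout (cyclopropane C1–C2–C3; ring A C1, C3, C4, C5, C10; ring B C5–C10; C14 methyl on C10; C11 on C7 with C13 methyl, C12 ester carbon and C15 methylene).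
Assumption: the enantiomeric sense of steps 3 and 7 is fixed by choosing the ligand antipode or cinchona pseudoenantiomer; the descriptors given are the ones required.
Assumption: 31 is drawn as its C4 enol; other tautomers would give the same anion.

**Step 1**
Reactants: 1 5-bromo-2-methylphenol; 2 benzyl bromide
Product: 3 2-(benzyloxy)-4-bromo-1-methylbenzene
Conditions: K2CO3, DMF, 25 °C
Reagents that add atoms: benzyl bromide, BrCc1ccccc1
Why: Williamson etherification masks the phenol as a benzyl ether that should withstand the enolate arylation, the zinc hydride reduction and the Appel conditions that follow.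

**Step 2**
Reactants: 3 aryl bromide; 4 dimethyl malonate; 5 iodomethane
Product: 7 dimethyl 2-[3-(benzyloxy)-4-methylphenyl]-2-methylpropanedioate, via arylmalonate 6 (not isolated)
Conditions: NaH, Pd(dba)2 (bis(dibenzylideneacetone)palladium, 2 mol %), P(t-Bu)3, THF, 70 °C; then MeI, 25 °C
Reagents that add atoms: dimethyl malonate, COC(=O)CC(=O)OC; iodomethane, CI
Why: Palladium-catalysed α-arylation of the malonate enolate (Buchwald–Hartwig-type enolate arylation) followed by C-methylation of the arylmalonate anion in the same flask builds the prochiral C11 centre; the unsubstituted malonate is arylated first because α-alkylmalonates couple poorly.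

**Step 3**
Reactants: 7 aryl(methyl)malonate; 8 dimethoxy(methyl)silane
Product: 10 methyl (2S)-2-[3-(benzyloxy)-4-methylphenyl]-3-hydroxy-2-methylpropanoate, via silyl ether 9 (not isolated)
Conditions: ZnEt2 (10 mol %), chiral tetradentate aminophenol ligand of the ProPhenol type (5 mol %), HSiMe(OMe)2, THF, 0 °C; then K2CO3 (cat.), MeOH, 0 °C
Reagents that add atoms: none
Why: Enantiotopic-group-selective hydrosilylation of a disubstituted malonic ester (catalytic desymmetrising mono-reduction) by a zinc hydride whose chiral pocket tells aryl from methyl should reduce only the pro-R ester, which sets C11 (2S here).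

**Step 4**
Reactants: 10 hydroxy ester; 11 iodine
Product: 12 methyl (2R)-2-[3-(benzyloxy)-4-methylphenyl]-3-iodo-2-methylpropanoate
Conditions: I2, PPh3, imidazole, toluene, 80 °C
Reagents that add atoms: iodine, II
Why: Appel iodination of the neopentyl alcohol through the alkoxyphosphonium ion is helped by aryl participation, which should return the unrearranged primary iodide because the other opening would place charge next to the ester; C11 is untouched and becomes R only through the new priority of CH2I.

**Step 5**
Reactants: 12 benzyl ether iodide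
Product: 13 methyl (2R)-2-(3-hydroxy-4-methylphenyl)-3-iodo-2-methylpropanoate
Conditions: BCl3, C6HMe5, CH2Cl2, −78 °C
Reagents that add atoms: none
Why: Lewis acid debenzylation with a cation scavenger frees the phenol without touching the alkyl iodide, which hydrogenolysis would not spare.

**Step 6**
Reactants: 13 phenol; 14 methanol
Product: 16 methyl (2R)-2-(6,6-dimethoxy-4-methyl-3-oxocyclohexa-1,4-dien-1-yl)-3-iodo-2-methylpropanoate, via methoxyphenol 15 (not isolated)
Conditions: PhI(OAc)2 (2.2 equiv), MeOH, 0 → 25 °C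
Reagents that add atoms: methanol, CO
Why: Hypervalent-iodine oxidative dearomatisation oxidises the phenol twice in methanol, first to the para-methoxyphenol (methanol attacks C8, para to the phenol oxygen) and then to the p-quinone monoketal, so that C5 is a free ketone and C8 a masked one.

**Step 7**
Reactants: 16 quinone monoketal; 17 tert-butyl hydroperoxide
Product: 18 methyl (2R)-2-[(1S,6R)-5,5-dimethoxy-1-methyl-2-oxo-7-oxabicyclo[4.1.0]hept-3-en-4-yl]-3-iodo-2-methylpropanoate
Conditions: t-BuOOH, NaOH (aq), N-(9-anthracenylmethyl)cinchoninium- or cinchonidinium-type phase-transfer catalyst (10 mol %, pseudoenantiomer giving the (9R)-epoxide 18 as drawn), toluene, 0 °C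
Reagents that add atoms: tert-butyl hydroperoxide, CC(C)(C)OO
Why: Weitz–Scheffer nucleophilic epoxidation under chiral phase-transfer catalysis should add the hydroperoxide anion to C9, the only unhindered enone β-carbon (C7 is shielded by quaternary C11), with the cinchona ion pair selecting the face to give the (9R)-epoxide that fixes the absolute configuration of ring B.

**Step 8**
Reactants: 18 epoxy enone; 19 vinylmagnesium bromide
Product: 20 methyl (2R)-2-[(1S,2R,6R)-2-ethenyl-2-hydroxy-5,5-dimethoxy-1-methyl-7-oxabicyclo[4.1.0]hept-3-en-4-yl]-3-iodo-2-methylpropanoate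
Conditions: CH2=CHMgBr, THF, −78 °C
Reagents that add atoms: vinylmagnesium bromide, C=C[Mg]Br
Why: Grignard 1,2-addition to the epoxy ketone should occur anti to the epoxide oxygen, giving the cis-hydroxy epoxide with the vinyl group trans to the epoxide oxygen; the hindered ester and the neopentyl iodide should not react at −78 °C.

**Step 9**
Reactants: 20 epoxy alcohol
Product: 21 methyl (2R)-2-[(4R,5R)-4-ethenyl-5-hydroxy-6,6-dimethoxy-4-methyl-3-oxocyclohex-1-en-1-yl]-3-iodo-2-methylpropanoate
Conditions: BF3·OEt2, CH2Cl2, −78 °C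
Reagents that add atoms: none
Why: Semipinacol rearrangement of a 2,3-epoxy alcohol: BF3 opens the epoxide at tertiary C10 and the vinyl group, antiperiplanar to the breaking C10–O bond, migrates from C5 to C10 with inversion while C5 becomes the enone carbonyl, which creates the C10 quaternary centre with the retained C9 hydroxyl cis to the C10 methyl and trans to the vinyl group.

**Step 10**
Reactants: 21 hydroxy ketone; 22 tert-butyldimethylsilyl trifluoromethanesulfonate
Product: 23 methyl (2R)-2-[(4R,5R)-5-[(tert-butyldimethylsilyl)oxy]-4-ethenyl-6,6-dimethoxy-4-methyl-3-oxocyclohex-1-en-1-yl]-3-iodo-2-methylpropanoate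
Conditions: TBSOTf, 2,6-lutidine, CH2Cl2, −78 → −20 °C
Reagents that add atoms: tert-butyldimethylsilyl trifluoromethanesulfonate, CC(C)(C)[Si](C)(C)OS(=O)(=O)C(F)(F)F
Why: Silylation with the silyl triflate protects the hindered β-hydroxyl against retro-aldol cleavage in step 11 and supplies the bulky C9 substituent used for facial control in step 13.

**Step 11**
Reactants: 23 silyl ether ketone; 24 ethynylmagnesium bromide; 25 acetic anhydride
Product: 27 methyl (2R)-2-[(3S,4R,5R)-3-acetoxy-5-[(tert-butyldimethylsilyl)oxy]-4-ethenyl-3-ethynyl-6,6-dimethoxy-4-methylcyclohex-1-en-1-yl]-3-iodo-2-methylpropanoate, via magnesium alkoxide 26 (not isolated)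
Conditions: HC≡CMgBr, THF, 0 → 25 °C; then Ac2O, 0 → 25 °C
Reagents that add atoms: ethynylmagnesium bromide, C#C[Mg]Br; acetic anhydride, CC(=O)OC(C)=O
Why: Acetylide 1,2-addition to the non-enolisable enone carbonyl followed by O-acetylation of the tertiary magnesium alkoxide gives the 3-acetoxy-1,5-enyne; attack anti to the pseudoaxial C10 methyl should place the ethynyl group cis to the vinyl group, and the C5 configuration is lost again in step 13.

**Step 12**
Reactants: 27 acetate ketal; 28 water
Product: 29 methyl (2R)-2-[(3S,4R,5R)-3-acetoxy-5-[(tert-butyldimethylsilyl)oxy]-4-ethenyl-3-ethynyl-4-methyl-6-oxocyclohex-1-en-1-yl]-3-iodo-2-methylpropanoate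
Conditions: PPTS, acetone/H2O, 40 °C
Reagents that add atoms: water, O
Why: Mild acid-catalysed hydrolysis of the allylic dimethyl ketal through the conjugated oxocarbenium ion unveils the C8 ketone, while the secondary TBS ether and the tertiary acetate should survive.

**Step 13**
Reactants: 29 ring B enone with C5 ethynyl acetate and C10 vinyl
Product: 30 tricyclic dienyl acetate (ring A with C4=C5 and C4 OAc; cyclopropane C1–C2–C3 syn to the C10 methyl; 1R,3S,9R,10S,11R)
Conditions: Ph3PAuNTf2 (5 mol %, silver-free), CH2Cl2, 25 °C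
Reagents that add atoms: none
Why: Monovalent gold π-activates the terminal alkyne, the acetate carbonyl adds 5-exo-dig to C4 to give a 1,3-dioxolenium ion, and collapse of that ion completes the 1,2-acyloxy shift to a vinyl gold carbenoid at C3 beside the new C4=C5 enol acetate, which then cyclopropanates the C1=C2 vinyl group on C10. The closest known reaction type is the Rautenstrauch-type cycloisomerisation of 3-acyloxy-1,5-enynes to bicyclo[3.1.0]hex-2-en-2-yl esters under gold or platinum catalysis. Ring A closes 5-exo-trig (C3 onto C1 along C3–C4–C5–C10–C1) and the cyclopropane is the three-membered ring of the same [2+1] addition (C3–C1 and C3–C2). Of the new stereocentres, C3 is tied to C1 by the obligatory cis fusion, and C1 is set by the C10 quaternary centre: in the reacting vinyl rotamer C2 sits gauche to the C10 methyl and anti to the C9 methine with its OTBS group, so the methylene should form syn to the methyl (1R,3S). The step needs 1,2- over 1,3-acyloxy migration, which the terminal alkyne secures; it needs the vinyl group to win over C6=C7, which is electron-poor and out of reach because ring B holds C4=C5–C6=C7 s-trans; and it needs the tertiary acetate not to ionise, which the C8 carbonyl ensures by cross-conjugation of the would-be cation. C5 becomes trigonal, so any C5 epimer from step 11 converges, and the silver-free catalyst should leave the alkyl iodide alone.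

**Step 14**
Reactants: 30 tricyclic dienyl acetate; 14 methanol
Product: 31 tricyclic C4 dienol (vinylogous diketone; 1R,3S,9R,10S,11R)
Conditions: K2CO3 (cat.), MeOH, −10 °C; pH 5 buffer
Reagents that add atoms: none
Why: Transesterification of the vinylogous enol ester should be fast with catalytic carbonate because the leaving group is a doubly vinylogous carboxylate, and low temperature with short contact keeps O8 of the anion from alkylating the neopentyl iodide.

**Step 15**
Reactants: 31 dienol; 32 N-phenylbis(trifluoromethanesulfonimide)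
Product: 33 tricyclic C4 dienyl triflate with C15 iodide (1R,3S,9R,10S,11R)
Conditions: PhNTf2, Et3N, DMAP (cat.), CH2Cl2, 0 °C
Reagents that add atoms: N-phenylbis(trifluoromethanesulfonimide), O=S(=O)(N(c1ccccc1)S(=O)(=O)C(F)(F)F)C(F)(F)F
Why: O-sulfonylation of the ambident vinylogous diketonate is expected at O4, which is flanked only by the cyclopropane methine, and not at O8, which is buried between the C9 silyl ether and quaternary C11.

**Step 16**
Reactants: 33 dienyl triflate iodide (two molecules); 34 zinc
Product: 37 bis(tert-butyldimethylsilyl) ether of cycloshizukaol A, via alkylzinc iodide 35 (not isolated), via linear dimer 36 (not isolated)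
Conditions: Zn dust, LiCl, THF/DMA, 40 °C; decant; slow addition to Pd2(dba)3 (tris(dibenzylideneacetone)dipalladium, 5 mol %), SPhos, THF, 50 °C, 2 mM
Reagents that add atoms: none
Why: LiCl-assisted zinc insertion into the β-ester alkyl iodide gives a chelated zinc homoenolate without β-hydrogen, and two successive Negishi couplings with the C4 dienyl triflates (intermolecular, then 12-membered macrocyclisation of the linear dimer) join the halves head to tail; closure within one monomer is impossible because ring B holds C4=C5–C6=C7 s-trans.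

**Step 17**
Reactants: 37 bis-silyl ether
Product: 38 cycloshizukaol A
Conditions: HF·pyridine, pyridine, THF, 0 → 25 °C
Reagents that add atoms: none
Why: Fluoride-mediated desilylation with buffered HF·pyridine removes both hindered secondary TBS ethers under mildly acidic conditions that avoid base-induced epimerisation at C9 or α-ketol shift.

**Compound list**
1 | 5-bromo-2-methylphenol | Cc1ccc(Br)cc1O | starting material
2 | benzyl bromide | BrCc1ccccc1 | starting material
3 | 2-(benzyloxy)-4-bromo-1-methylbenzene | Cc1ccc(Br)cc1OCc1ccccc1 | intermediate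
4 | dimethyl malonate | COC(=O)CC(=O)OC | starting material
5 | iodomethane | CI | starting material
6 | dimethyl 2-[3-(benzyloxy)-4-methylphenyl]propanedioate (present as its sodium enolate) | COC(=O)C(C(=O)OC)c1ccc(C)c(OCc2ccccc2)c1 | intermediate
7 | dimethyl 2-[3-(benzyloxy)-4-methylphenyl]-2-methylpropanedioate | COC(=O)C(C)(C(=O)OC)c1ccc(C)c(OCc2ccccc2)c1 | intermediate
8 | dimethoxy(methyl)silane | CO[SiH](C)OC | starting material
9 | methyl (2S)-2-[3-(benzyloxy)-4-methylphenyl]-3-{[dimethoxy(methyl)silyl]oxy}-2-methylpropanoate | Cc1ccc([C@](C)(C(=O)OC)CO[Si](C)(OC)OC)cc1OCc1ccccc1 | intermediate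
10 | methyl (2S)-2-[3-(benzyloxy)-4-methylphenyl]-3-hydroxy-2-methylpropanoate | Cc1ccc([C@](C)(C(=O)OC)CO)cc1OCc1ccccc1 | intermediate
11 | iodine | II | starting material
12 | methyl (2R)-2-[3-(benzyloxy)-4-methylphenyl]-3-iodo-2-methylpropanoate | Cc1ccc([C@](C)(C(=O)OC)CI)cc1OCc1ccccc1 | intermediate
13 | methyl (2R)-2-(3-hydroxy-4-methylphenyl)-3-iodo-2-methylpropanoate | Cc1ccc([C@](C)(C(=O)OC)CI)cc1O | intermediate
14 | methanol | CO | starting material
15 | methyl (2R)-2-(5-hydroxy-2-methoxy-4-methylphenyl)-3-iodo-2-methylpropanoate | COc1cc(C)c(O)cc1[C@](C)(C(=O)OC)CI | intermediate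
16 | methyl (2R)-2-(6,6-dimethoxy-4-methyl-3-oxocyclohexa-1,4-dien-1-yl)-3-iodo-2-methylpropanoate | O=C1C=C([C@](C)(C(=O)OC)CI)C(OC)(OC)C=C1C | intermediate
17 | tert-butyl hydroperoxide | CC(C)(C)OO | starting material
18 | methyl (2R)-2-[(1S,6R)-5,5-dimethoxy-1-methyl-2-oxo-7-oxabicyclo[4.1.0]hept-3-en-4-yl]-3-iodo-2-methylpropanoate | O=C1C=C([C@](C)(C(=O)OC)CI)C(OC)(OC)[C@@H]2O[C@]12C | intermediate
19 | vinylmagnesium bromide | C=C[Mg]Br | starting material
20 | methyl (2R)-2-[(1S,2R,6R)-2-ethenyl-2-hydroxy-5,5-dimethoxy-1-methyl-7-oxabicyclo[4.1.0]hept-3-en-4-yl]-3-iodo-2-methylpropanoate | C=C[C@@]1(O)C=C([C@](C)(C(=O)OC)CI)C(OC)(OC)[C@@H]2O[C@]12C | intermediate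
21 | methyl (2R)-2-[(4R,5R)-4-ethenyl-5-hydroxy-6,6-dimethoxy-4-methyl-3-oxocyclohex-1-en-1-yl]-3-iodo-2-methylpropanoate | O=C1C=C([C@](C)(C(=O)OC)CI)C(OC)(OC)[C@H](O)[C@@]1(C)C=C | intermediate
22 | tert-butyldimethylsilyl trifluoromethanesulfonate | CC(C)(C)[Si](C)(C)OS(=O)(=O)C(F)(F)F | starting material
23 | methyl (2R)-2-[(4R,5R)-5-[(tert-butyldimethylsilyl)oxy]-4-ethenyl-6,6-dimethoxy-4-methyl-3-oxocyclohex-1-en-1-yl]-3-iodo-2-methylpropanoate | O=C1C=C([C@](C)(C(=O)OC)CI)C(OC)(OC)[C@H](O[Si](C)(C)C(C)(C)C)[C@@]1(C)C=C | intermediate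
24 | ethynylmagnesium bromide | C#C[Mg]Br | starting material
25 | acetic anhydride | CC(=O)OC(C)=O | starting material
26 | bromomagnesium alkoxide of the (3S,4R,5R) C5 ethynyl carbinol (27 with OMgBr in place of OAc) | C1=C([C@](C)(C(=O)OC)CI)C(OC)(OC)[C@H](O[Si](C)(C)C(C)(C)C)[C@@](C)(C=C)[C@@]1(O[Mg]Br)C#C | intermediate
27 | methyl (2R)-2-[(3S,4R,5R)-3-acetoxy-5-[(tert-butyldimethylsilyl)oxy]-4-ethenyl-3-ethynyl-6,6-dimethoxy-4-methylcyclohex-1-en-1-yl]-3-iodo-2-methylpropanoate | C1=C([C@](C)(C(=O)OC)CI)C(OC)(OC)[C@H](O[Si](C)(C)C(C)(C)C)[C@@](C)(C=C)[C@@]1(OC(C)=O)C#C | intermediate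
28 | water | O | starting material
29 | methyl (2R)-2-[(3S,4R,5R)-3-acetoxy-5-[(tert-butyldimethylsilyl)oxy]-4-ethenyl-3-ethynyl-4-methyl-6-oxocyclohex-1-en-1-yl]-3-iodo-2-methylpropanoate | C1=C([C@](C)(C(=O)OC)CI)C(=O)[C@H](O[Si](C)(C)C(C)(C)C)[C@@](C)(C=C)[C@@]1(OC(C)=O)C#C | intermediate
30 | tricyclic dienyl acetate: cyclopropane C1–C2–C3 fused to cyclopentene ring A (C4=C5, OAc on C4), fused at C5–C10 to ring B (C6=C7, C8=O, C9 OTBS, C10 CH3); C7 bears (R)-C(CH3)(CO2CH3)CH2I; 1R,3S,9R,10S | CC(=O)OC2=C3C=C([C@](C)(C(=O)OC)CI)C(=O)[C@H](O[Si](C)(C)C(C)(C)C)[C@@]3(C)[C@@H]3C[C@H]23 | intermediate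
31 | tricyclic C4 dienol (30 with OH in place of OAc; vinylogous diketone) | OC2=C3C=C([C@](C)(C(=O)OC)CI)C(=O)[C@H](O[Si](C)(C)C(C)(C)C)[C@@]3(C)[C@@H]3C[C@H]23 | intermediate
32 | N-phenylbis(trifluoromethanesulfonimide) | O=S(=O)(N(c1ccccc1)S(=O)(=O)C(F)(F)F)C(F)(F)F | starting material
33 | tricyclic C4 dienyl triflate (30 with OTf in place of OAc) | FC(F)(F)S(=O)(=O)OC2=C3C=C([C@](C)(C(=O)OC)CI)C(=O)[C@H](O[Si](C)(C)C(C)(C)C)[C@@]3(C)[C@@H]3C[C@H]23 | intermediate
34 | zinc | [Zn] | starting material
35 | alkylzinc iodide of 33 (C15–ZnI) | FC(F)(F)S(=O)(=O)OC2=C3C=C([C@](C)(C(=O)OC)C[Zn]I)C(=O)[C@H](O[Si](C)(C)C(C)(C)C)[C@@]3(C)[C@@H]3C[C@H]23 | intermediate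
36 | linear head-to-tail dimer with one C4 triflate and one C15 zinc iodide | FC(F)(F)S(=O)(=O)OC2=C3C=C([C@](C)(C(=O)OC)CC4=C5C=C([C@](C)(C(=O)OC)C[Zn]I)C(=O)[C@H](O[Si](C)(C)C(C)(C)C)[C@@]5(C)[C@@H]5C[C@H]45)C(=O)[C@H](O[Si](C)(C)C(C)(C)C)[C@@]3(C)[C@@H]3C[C@H]23 | intermediate
37 | 9,9'-bis(tert-butyldimethylsilyl) ether of cycloshizukaol A | COC(=O)[C@]1(C)CC2=C3C=C(C(=O)[C@H](O[Si](C)(C)C(C)(C)C)[C@@]3(C)[C@@H]3C[C@H]23)[C@](C)(C(=O)OC)CC2=C3C=C1C(=O)[C@H](O[Si](C)(C)C(C)(C)C)[C@@]3(C)[C@@H]1C[C@H]21 | intermediate
38 | cycloshizukaol A (each half 1R,3S,9R,10S,11R) | COC(=O)[C@]1(C)CC2=C3C=C(C(=O)[C@H](O)[C@@]3(C)[C@@H]3C[C@H]23)[C@](C)(C(=O)OC)CC2=C3C=C1C(=O)[C@H](O)[C@@]3(C)[C@@H]1C[C@H]21 | target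

**Step count**
Total steps: 17. Longest linear sequence: 17 steps (1 to 38); the route is linear, with two molecules of 33 joined in step 16.

**Steps most likely to fail**

Step 13. The cyclopropanation may lose facial control, with the methylene delivered anti to the C10 methyl, or the gold-bound alkyne may be drained by 1,3-acyloxy migration or acetate ionisation. The fallback sets out from 29 and comes back at 31, and it separates carbene formation from the acyloxy shift. Hydration of the alkyne with Hg(OTf)2 in wet acetonitrile would give the acetoxy methyl ketone F1. Condensation with tert-butoxybis(dimethylamino)methane would give the enaminone F2, and diazo transfer with tosyl azide would give the diazo ketone F3. Intramolecular cyclopropanation with Rh2(OAc)4, or with a chiral dirhodium carboxamidate whose ligand sphere can be matched to the substrate to steer the vinyl face, would give the tricyclic acetoxy ketone F4. SmI2 in THF/MeOH at −78 °C would then remove the C5 acetoxy group, which is α to the C4 ketone, to give dienol 31.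

Step 16. Oligomerisation may outrun macrocyclisation, or the alkylzinc may be protonated, or the dienone reduced by zinc, before coupling. The fallback sets out from 30 and 33 and comes back at 36, then 37, and it makes the two couplings separate events. Zinc insertion into acetate 30 would give the alkylzinc acetate F5, which carries no triflate. Decanted from excess zinc, it would be coupled with triflate 33 under zerovalent palladium, the neopentyl iodide of 33 being inert, to give the linear acetate iodide F6. Methanolysis would give the linear dienol iodide F7 and triflation the linear triflate iodide F8. Zinc insertion would then give 36 as a discrete species, which would be cyclised to 37 by syringe-pump addition to the palladium catalyst at high dilution.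

Step 7. Enantioface discrimination by the phase-transfer catalyst may be poor, or the α-methyl enone may react sluggishly. The fallback sets out from 16 and comes back at 21, and it replaces catalyst control by hydroxyl direction and separation. Vinylmagnesium bromide would be added first to give the vinyl dienol F9 as a mixture of C5 epimers. VO(acac)2 with t-BuOOH would deliver oxygen syn to the hydroxyl at C9=C10, giving 20 together with the diastereomeric epoxy alcohol F10. Both would rearrange with BF3·OEt2, and 21 would be separated by chromatography from the diastereomeric hydroxy ketone F11, which differs in the sense of ring B relative to C11.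

**Further compounds**
F1 | step 13 | methyl (2R)-2-[(3R,4R,5R)-3-acetoxy-3-acetyl-5-[(tert-butyldimethylsilyl)oxy]-4-ethenyl-4-methyl-6-oxocyclohex-1-en-1-yl]-3-iodo-2-methylpropanoate | C1=C([C@](C)(C(=O)OC)CI)C(=O)[C@H](O[Si](C)(C)C(C)(C)C)[C@@](C)(C=C)[C@@]1(OC(C)=O)C(C)=O
F2 | step 13 | (E)-3-(dimethylamino)propenoyl analogue of F1 (enaminone) | C1=C([C@](C)(C(=O)OC)CI)C(=O)[C@H](O[Si](C)(C)C(C)(C)C)[C@@](C)(C=C)[C@@]1(OC(C)=O)C(=O)/C=C/N(C)C
F3 | step 13 | diazoacetyl analogue of F1 (α-diazo ketone) | C1=C([C@](C)(C(=O)OC)CI)C(=O)[C@H](O[Si](C)(C)C(C)(C)C)[C@@](C)(C=C)[C@@]1(OC(C)=O)C(=O)C=[N+]=[N-]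
F4 | step 13 | tricyclic C5 acetoxy C4 ketone (C5 sp3, cyclopropane as in 31) | CC(=O)O[C@]12C=C([C@](C)(C(=O)OC)CI)C(=O)[C@H](O[Si](C)(C)C(C)(C)C)[C@@]1(C)[C@@H]1C[C@@H]1C2=O
F5 | step 16 | alkylzinc iodide of dienyl acetate 30 | CC(=O)OC2=C3C=C([C@](C)(C(=O)OC)C[Zn]I)C(=O)[C@H](O[Si](C)(C)C(C)(C)C)[C@@]3(C)[C@@H]3C[C@H]23
F6 | step 16 | linear dimer with C4 acetate and C15 iodide | CC(=O)OC2=C3C=C([C@](C)(C(=O)OC)CC4=C5C=C([C@](C)(C(=O)OC)CI)C(=O)[C@H](O[Si](C)(C)C(C)(C)C)[C@@]5(C)[C@@H]5C[C@H]45)C(=O)[C@H](O[Si](C)(C)C(C)(C)C)[C@@]3(C)[C@@H]3C[C@H]23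
F7 | step 16 | linear dimer with C4 enol and C15 iodide | OC2=C3C=C([C@](C)(C(=O)OC)CC4=C5C=C([C@](C)(C(=O)OC)CI)C(=O)[C@H](O[Si](C)(C)C(C)(C)C)[C@@]5(C)[C@@H]5C[C@H]45)C(=O)[C@H](O[Si](C)(C)C(C)(C)C)[C@@]3(C)[C@@H]3C[C@H]23
F8 | step 16 | linear dimer with C4 triflate and C15 iodide | FC(F)(F)S(=O)(=O)OC2=C3C=C([C@](C)(C(=O)OC)CC4=C5C=C([C@](C)(C(=O)OC)CI)C(=O)[C@H](O[Si](C)(C)C(C)(C)C)[C@@]5(C)[C@@H]5C[C@H]45)C(=O)[C@H](O[Si](C)(C)C(C)(C)C)[C@@]3(C)[C@@H]3C[C@H]23
F9 | step 7 | methyl (2R)-2-(3-ethenyl-3-hydroxy-6,6-dimethoxy-4-methylcyclohexa-1,4-dien-1-yl)-3-iodo-2-methylpropanoate (C3 epimers) | C=CC1(O)C=C([C@](C)(C(=O)OC)CI)C(OC)(OC)C=C1C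
F10 | step 7 | (1R,2S,6S) ring diastereomer of 20 | C=C[C@]1(O)C=C([C@](C)(C(=O)OC)CI)C(OC)(OC)[C@H]2O[C@@]12C
F11 | step 7 | (4S,5S) ring diastereomer of 21 | O=C1C=C([C@](C)(C(=O)OC)CI)C(OC)(OC)[C@@H](O)[C@]1(C)C=C
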